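Read at 1.3 min, the green run already holds 0.0178 M of product and the blue run 0.0085 M. The two flasks have the same charges of starting material and free catalyst, and differ in coupling partner, 0.180 M against 0.0600 M.

| flask | starting material | coupling partner | free catalyst | time |
|---|---|---|---|---|
| blue | 0.0500 M | 0.0600 M | 2.50 × 10⁻⁴ M |  |
| green | 0.0500 M | 0.180 M | 2.50 × 10⁻⁴ M |  |
| teal | 0.0500 M | 0.0300 M | 1.30 × 10⁻⁴ M | 6.5 min |

- blue run (time / min: [product] / M): 1.3: 0.0085; 2.6: 0.0178; 3.9: 0.0275; 5.2: 0.0359; 6.5: 0.0410
- green run (time / min: [product] / M): 1.3: 0.0178; 2.6: 0.0409; 3.9: 0.0486; 5.2: 0.0503; 6.5: 0.0505

(scatter of a reading: 4 × 10⁻⁴ M)

- Overall: starting material + coupling partner -> product, with free catalyst as catalyst.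
- Constant volume, constant temperature.
- The analysis sees a species whether free or bound.
- "The second partner" is coupling partner.
- An order is taken over about fifteen percent of the charge, up and down.

* order of the initial rate in [coupling partner], near the charge of the blue run, the rate being that where two percent of its starting material are product
* product in the teal run at 6.5 min, as a share of the starting material charged

Two numbers from the blue run seem not to go together. Up to 1.3 min the blue run makes product at 0.00654 M/min, yet between 2.6 min and 3.9 min it makes product at 0.00746 M/min, which is faster, although [starting material] and [coupling partner] have both fallen.

The reckoning here therefore lets product speed its own making. The green run climbs from 0.0137 M/min over its first reading interval to 0.0178 M/min over its second. Taking the rest of the green rate as steady across these two intervals, the gain in rate divided by the gain in the product [starting material][coupling partner][product], each concentration taken at the middle of its interval, gives 142 /M²/min, the self-speeding coefficient.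

Taking this part off the blue rate leaves a remainder of 0.00500 M/min in the first interval, at a mean [coupling partner] of 0.0557 M. Between 3.9 min and 5.2 min the remainder is 0.00413 M/min, at a mean [coupling partner] of 0.0283 M. Although [starting material] differs between these intervals, the reckoning reads the two remainders as an order in [coupling partner] of 0.281, and this reading is its answer for the order asked, the self-speeding part being set aside near the start.

In the teal run, coupling partner is the limiting reagent. Taking the later blue remainder as proportional to catalyst, which neither run tests, and carrying it to the teal charge of coupling partner gives 0.00218 M/min, and so a first answer of 0.0142 M of product at 6.5 min. Going round once more with half that product as the mean, and adding the self-speeding part, gives 0.0196 M, a share of 39.2%.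

The forecast gives 0.62 and 25%, holding that “Tripling the charge of coupling partner only about doubles the rate”. This reckoning differs, with a lower order and a higher share.

The flask gives an order of 0.34 and, in the teal run, 34.6%, from these steps:

    free catalyst + starting material → loaded catalyst + by-product (3966 /M/min)
    loaded catalyst + coupling partner → product + free catalyst (1236 /M/min)
    free catalyst + starting material ⇌ idle catalyst-substrate complex, settled at all times (133.0 /M)
    starting material + coupling partner + product → 2 product (166.2 /M²/min)

In the teal run the two catalyst steps ran from the start, with 51.2% of the catalyst held near the start as idle catalyst-substrate complex. The step of starting material, coupling partner and product ran beside them as product gathered, at 0.00119 M/min at 6.5 min, when the teal run holds 0.0173 M of product and 0.0127 M of coupling partner. In the green run at 1.67 min, with 0.0250 M of product, the coefficient read from the readings, 142 /M²/min, puts that step at 0.0138 M/min.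

The earlier runs and the new flask stem from a simulated flask with made-up constants.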